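**Plan** (target numbered as a naphthalene-1,4-dione: C1(=O), C2(OMe), C3H, C4(=O), C4a, C5H, C6(CH2Ar), C7(CH3), C8(Ar), C8a)

- Retrosynthesis cuts, in order: the two phenolic O–benzyl bonds; then C4–C4a and C1–C8a of the quinone ring, which leaves an aryllithium at C8a and 3-methoxycyclobut-3-ene-1,2-dione holding C1–C4; then C8a–I (from C8a–N), the C8–aryl bond and the C6–CH2 bond, back to 2-bromo-3-methylaniline.
- Enabling feature: the quinone ring atoms C1(=O)–C2(OMe)=C3H–C4(=O) are a methoxycyclobutenedione in expanded form, joined to the benzo ring at C8a and C4a. C4a–H is the only free position ortho to C8a because C8 carries the aryl group, so ring closure can occur only there.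
- Forward order: the benzo ring is bought and substituted (iodination para to NH2, Negishi benzylation at C6, Suzuki arylation at C8, NH2 to I to Li at C8a). The aryllithium adds to the ketone carbonyl of the semisquarate, the four-membered ring is expanded to the quinone ring last, and hydrogenolysis frees the phenols.
- Stereochemistry: the target has no stereocentre. The carbinol centres of 12 and 15 are racemic and are destroyed.

Key step: step 8

Assumption: the C8–aryl bond has no ortho substituent on the pendant ring and is treated as freely rotating, so no axis needs to be controlled; compounds 1, 3, 7 and 11 are taken as commercial.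

**Route**

Step 1
Reactants: 1 2-bromo-3-methylaniline
Product: 2 2-bromo-4-iodo-3-methylaniline
Conditions: NIS, MeCN, 0 to 25 °C
Reagents that add atoms: N-iodosuccinimide, O=C1CCC(=O)N1I
Why: Electrophilic aromatic iodination, in which the amino group should direct to its para position (C4), since C2 is blocked by bromine and the remaining ortho position C6 is less favoured than para.

Step 2
Reactants: 3 4-(benzyloxy)-3-methoxybenzyl alcohol
Product: 4 4-(benzyloxy)-3-methoxybenzyl chloride
Conditions: SOCl2, DMF (cat.), CH2Cl2, 0 °C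
Reagents that add atoms: thionyl chloride, O=S(Cl)Cl
Why: Deoxychlorination of an electron-rich benzylic alcohol through its chlorosulfite, to which the aryl benzyl ether and the methyl ether are inert.

Step 3
Reactants: 4 4-(benzyloxy)-3-methoxybenzyl chloride; 2 2-bromo-4-iodo-3-methylaniline
Product: 6 4-[4-(benzyloxy)-3-methoxybenzyl]-2-bromo-3-methylaniline, via benzylzinc chloride 5 (not isolated)
Conditions: Zn dust, LiCl, THF, 25 °C; then 2, Pd(PPh3)4 (cat.), THF, 25–50 °C
Reagents that add atoms: none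
Why: Negishi coupling of a benzylic zinc chloride, in which oxidative addition into the C–I bond should be much faster than into the C–Br bond flanked by NH2 and CH3, and the organozinc reagent tolerates the free aniline.

Step 4
Reactants: 6 4-[4-(benzyloxy)-3-methoxybenzyl]-2-bromo-3-methylaniline; 7 4-(benzyloxy)-3-methoxyphenylboronic acid
Product: 8 2-[4-(benzyloxy)-3-methoxyphenyl]-4-[4-(benzyloxy)-3-methoxybenzyl]-3-methylaniline
Conditions: Pd(OAc)2 (cat.), SPhos, K3PO4, toluene/H2O, 100 °C
Reagents that add atoms: none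
Why: Suzuki–Miyaura coupling, in which the bulky electron-rich dialkylbiarylphosphine should allow oxidative addition at the doubly ortho-substituted bromide while the amine and benzyl ethers tolerate the base.

Step 5
Reactants: 8 2-[4-(benzyloxy)-3-methoxyphenyl]-4-[4-(benzyloxy)-3-methoxybenzyl]-3-methylaniline
Product: 10 1-[4-(benzyloxy)-3-methoxybenzyl]-3-[4-(benzyloxy)-3-methoxyphenyl]-4-iodo-2-methylbenzene, via arenediazonium tosylate 9 (not isolated)
Conditions: NaNO2, TsOH·H2O, KI, MeCN/H2O, 10 to 25 °C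
Reagents that add atoms: potassium iodide, [K+].[I-]
Why: Sandmeyer-type diazotisation–iodination with iodide present from the start, so that electron transfer from iodide to the diazonium ion should outrun azo coupling onto the twisted pendant ring, and the benzyl ethers are stable to TsOH at 25 °C.

Step 6
Reactants: 11 dimethyl squarate (3,4-dimethoxycyclobut-3-ene-1,2-dione)
Product: 13 3-methoxycyclobut-3-ene-1,2-dione (methyl semisquarate), via hydroxycyclobutenone 12 (not isolated)
Conditions: LiAlH(OtBu)3, THF, −78 to −20 °C; then conc. HCl (cat.), CH2Cl2, 25 °C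
Reagents that add atoms: none
Why: Hydride 1,2-reduction of one carbonyl, followed by acid-induced ionisation of the allylic alcohol to a methoxy-stabilised cyclobutenyl cation, hydration and loss of methanol (a net 1,3-carbonyl transposition), the standard reaction type for preparing semisquarate esters.

Step 7
Reactants: 10 1-[4-(benzyloxy)-3-methoxybenzyl]-3-[4-(benzyloxy)-3-methoxyphenyl]-4-iodo-2-methylbenzene; 13 3-methoxycyclobut-3-ene-1,2-dione
Product: 15 4-{2-[4-(benzyloxy)-3-methoxyphenyl]-4-[4-(benzyloxy)-3-methoxybenzyl]-3-methylphenyl}-4-hydroxy-3-methoxycyclobut-2-en-1-one (racemic), via aryllithium 14 (not isolated)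
Conditions: n-BuLi, THF, −78 °C; then cannulate into 13, THF, −78 °C; aq. NH4Cl
Reagents that add atoms: none
Why: Iodine–lithium exchange followed by 1,2-addition of the aryllithium, which should attack the ketone carbonyl C2 of 13 (next to C–OMe) because the C1 carbonyl is a deactivated vinylogous ester; the carbinol centre forms racemic and is destroyed in step 8.

Step 8
Reactants: 15 4-{2-[4-(benzyloxy)-3-methoxyphenyl]-4-[4-(benzyloxy)-3-methoxybenzyl]-3-methylphenyl}-4-hydroxy-3-methoxycyclobut-2-en-1-one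
Product: 18 8-[4-(benzyloxy)-3-methoxyphenyl]-6-[4-(benzyloxy)-3-methoxybenzyl]-2-methoxy-7-methylnaphthalene-1,4-dione, via dienylketene 16 (not isolated), via hydroquinone 17 (not isolated)
Conditions: p-xylene, 138 °C; then Ag2O, 25 °C
Reagents that add atoms: none
Why: Heating opens the cyclobutenone by thermal conrotatory 4π-electrocyclic cleavage of its C1–C4 bond, the hydroxyl rotating outward and the aryl group inward, to give (Z)-dienylketene 16 with the ketene carbon held over the arene. A disrotatory 6π-electrocyclisation (formally 6-endo attack of the arene ortho carbon on the ketene) then closes the six-membered ring from the four cyclobutenone carbons and two arene carbons, and tautomerisation of the cyclohexadienone rearomatises to hydroquinone 17, which Ag2O dehydrogenates to quinone 18. The closest known reaction type is the Moore rearrangement of 4-aryl-4-hydroxycyclobutenones to 1,4-naphthoquinones. No stereocentre is formed, and the racemic carbinol centre of 15 is destroyed. The step needs torquoselectivity and regioselectivity: the donor OH secures outward rotation, closure can occur only at the one free ortho carbon because the other carries the aryl group, and the methoxy group ends at C2, next to the carbonyl peri to that aryl group, because in 15 the carbinol carbon is bonded to C–OMe.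

Step 9
Reactants: 18 8-[4-(benzyloxy)-3-methoxyphenyl]-6-[4-(benzyloxy)-3-methoxybenzyl]-2-methoxy-7-methylnaphthalene-1,4-dione
Product: 20 larreantin, via hydroquinone 19 (not isolated)
Conditions: H2 (1 atm), Pd/C, EtOAc/MeOH, 25 °C; then air, 25 °C
Reagents that add atoms: none
Why: Catalytic hydrogenolysis of the two aryl benzyl ethers, during which the quinone is reduced reversibly to its hydroquinone, followed by air oxidation of the electron-rich 2-methoxynaphthalene-1,4-diol back to the quinone; the diarylmethane, biaryl and methyl ethers should be inert.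

**Compound list**

1 | 2-bromo-3-methylaniline | Cc1cccc(N)c1Br | starting material
2 | 2-bromo-4-iodo-3-methylaniline | Cc1c(I)ccc(N)c1Br | intermediate
3 | 4-(benzyloxy)-3-methoxybenzyl alcohol | COc1cc(CO)ccc1OCc1ccccc1 | starting material
4 | 4-(benzyloxy)-3-methoxybenzyl chloride | COc1cc(CCl)ccc1OCc1ccccc1 | intermediate
5 | [4-(benzyloxy)-3-methoxybenzyl]zinc chloride | COc1cc(C[Zn]Cl)ccc1OCc1ccccc1 | intermediate (not isolated)
6 | 4-[4-(benzyloxy)-3-methoxybenzyl]-2-bromo-3-methylaniline | Cc1c(Cc2ccc(OCc3ccccc3)c(OC)c2)ccc(N)c1Br | intermediate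
7 | 4-(benzyloxy)-3-methoxyphenylboronic acid | COc1cc(B(O)O)ccc1OCc1ccccc1 | starting material
8 | 2-[4-(benzyloxy)-3-methoxyphenyl]-4-[4-(benzyloxy)-3-methoxybenzyl]-3-methylaniline | Cc1c(Cc2ccc(OCc3ccccc3)c(OC)c2)ccc(N)c1-c1ccc(OCc2ccccc2)c(OC)c1 | intermediate
9 | 2-[4-(benzyloxy)-3-methoxyphenyl]-4-[4-(benzyloxy)-3-methoxybenzyl]-3-methylbenzenediazonium p-toluenesulfonate | Cc1c(Cc2ccc(OCc3ccccc3)c(OC)c2)ccc([N+]#N)c1-c1ccc(OCc2ccccc2)c(OC)c1.Cc1ccc(S(=O)(=O)[O-])cc1 | intermediate (not isolated)
10 | 1-[4-(benzyloxy)-3-methoxybenzyl]-3-[4-(benzyloxy)-3-methoxyphenyl]-4-iodo-2-methylbenzene | Cc1c(Cc2ccc(OCc3ccccc3)c(OC)c2)ccc(I)c1-c1ccc(OCc2ccccc2)c(OC)c1 | intermediate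
11 | dimethyl squarate (3,4-dimethoxycyclobut-3-ene-1,2-dione) | COC1=C(OC)C(=O)C1=O | starting material
12 | 4-hydroxy-2,3-dimethoxycyclobut-2-en-1-one (racemic) | COC1=C(OC)C(O)C1=O | intermediate (not isolated)
13 | 3-methoxycyclobut-3-ene-1,2-dione (methyl semisquarate) | COC1=CC(=O)C1=O | intermediate
14 | {2-[4-(benzyloxy)-3-methoxyphenyl]-4-[4-(benzyloxy)-3-methoxybenzyl]-3-methylphenyl}lithium | [Li]c1ccc(Cc2ccc(OCc3ccccc3)c(OC)c2)c(C)c1-c1ccc(OCc2ccccc2)c(OC)c1 | intermediate (not isolated)
15 | 4-{2-[4-(benzyloxy)-3-methoxyphenyl]-4-[4-(benzyloxy)-3-methoxybenzyl]-3-methylphenyl}-4-hydroxy-3-methoxycyclobut-2-en-1-one (racemic) | COC1=CC(=O)C1(O)c1ccc(Cc2ccc(OCc3ccccc3)c(OC)c2)c(C)c1-c1ccc(OCc2ccccc2)c(OC)c1 | intermediate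
16 | (3Z)-4-{2-[4-(benzyloxy)-3-methoxyphenyl]-4-[4-(benzyloxy)-3-methoxybenzyl]-3-methylphenyl}-4-hydroxy-3-methoxybuta-1,3-dien-1-one (dienylketene, aryl group cis to the ketene chain) | O=C=C/C(OC)=C(\c1ccc(Cc2ccc(OCc3ccccc3)c(OC)c2)c(C)c1-c1ccc(OCc2ccccc2)c(OC)c1)O | intermediate (not isolated)
17 | 8-[4-(benzyloxy)-3-methoxyphenyl]-6-[4-(benzyloxy)-3-methoxybenzyl]-2-methoxy-7-methylnaphthalene-1,4-diol | COc1cc(O)c2cc(Cc3ccc(OCc4ccccc4)c(OC)c3)c(C)c(-c3ccc(OCc4ccccc4)c(OC)c3)c2c1O | intermediate (not isolated)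
18 | 8-[4-(benzyloxy)-3-methoxyphenyl]-6-[4-(benzyloxy)-3-methoxybenzyl]-2-methoxy-7-methylnaphthalene-1,4-dione | COC1=CC(=O)c2cc(Cc3ccc(OCc4ccccc4)c(OC)c3)c(C)c(-c3ccc(OCc4ccccc4)c(OC)c3)c2C1=O | intermediate
19 | 8-(4-hydroxy-3-methoxyphenyl)-6-(4-hydroxy-3-methoxybenzyl)-2-methoxy-7-methylnaphthalene-1,4-diol | COc1cc(O)c2cc(Cc3ccc(O)c(OC)c3)c(C)c(-c3ccc(O)c(OC)c3)c2c1O | intermediate (not isolated)
20 | larreantin, 8-(4-hydroxy-3-methoxyphenyl)-6-(4-hydroxy-3-methoxybenzyl)-2-methoxy-7-methylnaphthalene-1,4-dione | COC1=CC(=O)c2cc(Cc3ccc(O)c(OC)c3)c(C)c(-c3ccc(O)c(OC)c3)c2C1=O | target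

**Summary**

Total step count: 9. Longest linear sequence: 7 steps (steps 1, 3, 4, 5, 7, 8, 9).

Steps most likely to fail:

Step 5. The diazonium ion sits next to an electron-rich ring whose position para to the methoxy group can be reached, so intramolecular azo coupling, or hydroxy- and hydro-dediazoniation, may compete with iodide transfer. The fallback sets out from aniline 6 and exchanges nitrogen for oxygen before the biaryl exists. Diazotisation (NaNO2, aq. H2SO4/MeCN, 0 °C) should give the arenediazonium hydrogensulfate F1, and hydroxydediazoniation (Cu(NO3)2, Cu2O, H2O, 25 °C) should give 4-[4-(benzyloxy)-3-methoxybenzyl]-2-bromo-3-methylphenol F2. Suzuki–Miyaura coupling of F2 with 7 (Pd(OAc)2, SPhos, K3PO4, toluene/H2O, 100 °C) should give the biaryl phenol F3, and triflation (Tf2O, pyridine, CH2Cl2, 0 °C) the aryl triflate F4. Palladium-catalysed triflate-to-bromide exchange (Pd2(dba)3, t-BuBrettPhos, KBr, toluene, 100 °C) should give the aryl bromide F5. Bromine–lithium exchange of F5 (t-BuLi, THF, −78 °C) comes back to the route at aryllithium 14.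

Step 7. The aryllithium is shielded by the ortho aryl group, so proton transfer from the doubly benzylic CH2, slow addition, or twofold addition to the dione may take over. The fallback sets out from aniline 6 and forms the biaryl bond after the ring expansion. Diazotisation–iodination of 6 (NaNO2, TsOH·H2O, KI, MeCN/H2O), through the arenediazonium tosylate F6, should give 1-[4-(benzyloxy)-3-methoxybenzyl]-3-bromo-4-iodo-2-methylbenzene F7. Selective iodine–magnesium exchange (iPrMgCl·LiCl, THF, −40 °C) should give the less basic and less hindered arylmagnesium chloride F8, which is added to 13 at −78 °C to give the bromoaryl hydroxycyclobutenone F9. Thermolysis and Ag2O oxidation under the conditions of step 8, through the dienylketene F10 and the hydroquinone F11, should give the 8-bromoquinone F12. Suzuki–Miyaura coupling of F12 with 7 (Pd(OAc)2, SPhos, anhydrous K3PO4, toluene, 80 °C) comes back to the route at quinone 18.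

Step 3. Insertion into the C–Br bond, homocoupling of the electron-rich benzylzinc reagent, or its protonation by the amino group may erode the coupling. The fallback sets out from iodoaniline 2 and reverses the polarity of the partners. Iodine-selective Miyaura borylation (bis(pinacolato)diboron, PdCl2(dppf), KOAc, dioxane, 80 °C) should give the arylboronate F13. Suzuki–Miyaura coupling of F13 with benzyl chloride 4 (Pd(PPh3)4, K2CO3, dioxane/H2O, 80 °C) comes back to the route at 6.

**Further compounds**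

F1 | step 5 | 4-[4-(benzyloxy)-3-methoxybenzyl]-2-bromo-3-methylbenzenediazonium hydrogensulfate | Cc1c(Cc2ccc(OCc3ccccc3)c(OC)c2)ccc([N+]#N)c1Br.OS(=O)(=O)[O-]
F2 | step 5 | 4-[4-(benzyloxy)-3-methoxybenzyl]-2-bromo-3-methylphenol | Cc1c(Cc2ccc(OCc3ccccc3)c(OC)c2)ccc(O)c1Br
F3 | step 5 | 2-[4-(benzyloxy)-3-methoxyphenyl]-4-[4-(benzyloxy)-3-methoxybenzyl]-3-methylphenol | Cc1c(Cc2ccc(OCc3ccccc3)c(OC)c2)ccc(O)c1-c1ccc(OCc2ccccc2)c(OC)c1
F4 | step 5 | 2-[4-(benzyloxy)-3-methoxyphenyl]-4-[4-(benzyloxy)-3-methoxybenzyl]-3-methylphenyl trifluoromethanesulfonate | Cc1c(Cc2ccc(OCc3ccccc3)c(OC)c2)ccc(OS(=O)(=O)C(F)(F)F)c1-c1ccc(OCc2ccccc2)c(OC)c1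
F5 | step 5 | 1-[4-(benzyloxy)-3-methoxybenzyl]-3-[4-(benzyloxy)-3-methoxyphenyl]-4-bromo-2-methylbenzene | Cc1c(Cc2ccc(OCc3ccccc3)c(OC)c2)ccc(Br)c1-c1ccc(OCc2ccccc2)c(OC)c1
F6 | step 7 | 4-[4-(benzyloxy)-3-methoxybenzyl]-2-bromo-3-methylbenzenediazonium p-toluenesulfonate | Cc1c(Cc2ccc(OCc3ccccc3)c(OC)c2)ccc([N+]#N)c1Br.Cc1ccc(S(=O)(=O)[O-])cc1
F7 | step 7 | 1-[4-(benzyloxy)-3-methoxybenzyl]-3-bromo-4-iodo-2-methylbenzene | Cc1c(Cc2ccc(OCc3ccccc3)c(OC)c2)ccc(I)c1Br
F8 | step 7 | {4-[4-(benzyloxy)-3-methoxybenzyl]-2-bromo-3-methylphenyl}magnesium chloride | Cl[Mg]c1ccc(Cc2ccc(OCc3ccccc3)c(OC)c2)c(C)c1Br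
F9 | step 7 | 4-{4-[4-(benzyloxy)-3-methoxybenzyl]-2-bromo-3-methylphenyl}-4-hydroxy-3-methoxycyclobut-2-en-1-one (racemic) | COC1=CC(=O)C1(O)c1ccc(Cc2ccc(OCc3ccccc3)c(OC)c2)c(C)c1Br
F10 | step 7 | (3Z)-4-{4-[4-(benzyloxy)-3-methoxybenzyl]-2-bromo-3-methylphenyl}-4-hydroxy-3-methoxybuta-1,3-dien-1-one | O=C=C/C(OC)=C(\c1ccc(Cc2ccc(OCc3ccccc3)c(OC)c2)c(C)c1Br)O
F11 | step 7 | 6-[4-(benzyloxy)-3-methoxybenzyl]-8-bromo-2-methoxy-7-methylnaphthalene-1,4-diol | COc1cc(O)c2cc(Cc3ccc(OCc4ccccc4)c(OC)c3)c(C)c(Br)c2c1O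
F12 | step 7 | 6-[4-(benzyloxy)-3-methoxybenzyl]-8-bromo-2-methoxy-7-methylnaphthalene-1,4-dione | COC1=CC(=O)c2cc(Cc3ccc(OCc4ccccc4)c(OC)c3)c(C)c(Br)c2C1=O
F13 | step 3 | 2-bromo-3-methyl-4-(4,4,5,5-tetramethyl-1,3,2-dioxaborolan-2-yl)aniline | Cc1c(B2OC(C)(C)C(C)(C)O2)ccc(N)c1Br
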